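Subtract the blue run from the grey run, reading by reading: the two flasks have the same charges of starting material and partner, and the grey one has target besides, so the difference follows the added target.

| flask | starting material | partner | target | time |
|---|---|---|---|---|
| blue | 150 mM | 300 mM |  |  |
| grey | 150 mM | 300 mM | 45.0 mM |  |
| amber | 220 mM | 300 mM |  |  |
| red | 150 mM | 150 mM |  |  |
| violet | 50.0 mM | 900 mM |  | 35 h |

| blue run: time / h | blue run: [target] / mM | grey run: time / h | grey run: [target] / mM | amber run: time / h | amber run: [target] / mM | red run: time / h | red run: [target] / mM |
|---|---|---|---|---|---|---|---|
| 2.7 | 3.2 | 2.7 | 44.7 | 2.7 | 4.5 | 2.7 | 1.6 |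
| 8.1 | 16.1 | 8.1 | 50.8 | 8.1 | 22.2 | 8.1 | 11.3 |
| 15 | 28.9 | 15 | 58.1 | 15 | 42.0 | 15 | 22.4 |
| 24 | 41.3 | 24 | 63.8 | 24 | 59.9 | 24 | 33.5 |
| 35 | 47.8 | 35 | 63.4 | 35 | 72.3 | 35 | 43.2 |

(standard deviation of a reading: 0.4 mM)

- Overall: starting material + partner -> target.
- Constant volume, constant temperature.
- "The second partner" is partner.
- An order is taken over about fifteen percent of the charge, up and down.

1. the power of [partner] that the first rate follows, about the charge of the blue run; measure it at two percent of starting material made into target
2. the power of [starting material] that the first rate follows, about the charge of the blue run; measure it at two percent of starting material made into target (one fixed amount of target, the same in the runs compared)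
3. target in the violet run at 35 h, as a share of the starting material charged

That excess fell from 45.0 mM at the start to 15.6 mM at 35 h, so I treated the loss as pseudo-first-order at this partner charge, with constant 0.0303 h⁻¹. Its inverse, 33.0 h, I called the target lifetime: the time in which the excess of c(target) falls by a factor e at this partner charge. This is a reading, and it carries the scatter of the two readings behind it. The share made by 35 h hardly moved with the charge of starting material, 31.9% in the blue run and 32.9% in the amber run, so I reckoned the violet run as a share.

The blue run was flattening near one lifetime, so I gave the making step the same time constant. With the main step alone, I reckoned the violet run at 65.3%. Adding the loss at the blue lifetime brought this down to 36.7%, where the blue run read 31.9%. Then I let the loss depend on partner. Between the last two readings, I assumed the same gross making rate in the red run as in the blue, 1.94 mM h⁻¹, which gave a red loss constant of 0.0276 h⁻¹. Extended in a straight line to 900 mM of partner, this gave the violet run 0.0410 h⁻¹, a lifetime of 24.4 h, and a two-step share of 30.6%. Scaled by the blue reading, that made my figure 26.5%, though it rests on a small difference between two loss constants.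

The forecast, which gave orders of 0.6 in partner and 0.7 in starting material, held that the violet run “should reach its ceiling” and put it at 36%, higher than my figure.

The flask gave orders of 0.42 in partner and 0.64 in starting material, and 19.3% in the violet run, lower than my figure.

    starting material + partner → intermediate (1.548 L mol⁻¹ h⁻¹)
    intermediate → target (0.02308 h⁻¹)
    target → decomposed product (0.02218 h⁻¹)
    target + partner → side product (0.04968 L mol⁻¹ h⁻¹)

The violet run fell short because target reacts with partner to give side product, a step worth 17 percentage points there. At the charged 900 mM of partner, the target lifetime in the violet run came to 14.9 h, shorter than the 33.0 h I had read at 300 mM of partner from the grey and blue runs, and the two-step rule then gives 18.4%. Taking that step away lengthens the lifetime to 45.1 h, for which the rule gives 36.6%, and the violet run without the step stands at 36.4%.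

The readings are calculated for substances that don't exist, and the scatter is random.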